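**Plan**

1. The target is a 10-membered carbocycle (germacrane numbering: C1=C10 Z with the C14 methyl, C3 ester, C4=C5 E with the C15 methyl, C9 hydroxyl) cis-fused at C6/C7 to an α-methyl γ-lactone (O on C6, C12 carbonyl, C11 with the C13 methyl). The ring allylic alcohol C5H=C4(CH3)–C3H(O), flanked by the C6 stereocentre, is the retron of a reductive alkyne–aldehyde coupling that makes the C3–C4 bond, the E-alkene and the C3 stereocentre in one event.
2. Retrosynthetic cuts, in order: C3 O–acyl; C3–C4 (10-membered ring, from ynal 19); C9–C10 (alkenyl iodide 6 + aldehyde 15); C11–H; C6–C7 together with the lactone C–O (allyl bromide 9 + but-2-ynal 10); C1=C10 (iodo-olefination).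
3. Forward: the γ-lactone arises first (step 4), the chain is joined at C9–C10 (step 8), the 10-membered ring closes at C3–C4 (step 12), then desilylation at C3, esterification and desilylation at C9.
4. Stereochemistry: C6/C7 from a chiral chromium catalyst (closed transition state, cis-lactone); C11 by kinetic protonation on the open lactone face; C9 from the chiral ligand of the chromium alkenylation; C1=C10 Z from the iodo-ylide olefination; C4=C5 E from cis addition of H and C3 to the alkyne; C3 relayed from C6 through allylic 1,3-strain during ring closure; the acyl stereocentre is purchased as (R)-2-methylbutanoic acid.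

Key step: step 12

Remark: but-2-ynal (10) is taken as purchasable, and in steps 4 and 8 the ligand enantiomer is the one that delivers the configuration drawn, which the first batch would have to confirm.

**Route**

Step 1
Reactants: 1 3-[(tert-butyldimethylsilyl)oxy]propanal; 2 ethyltriphenylphosphonium iodide
Product: 6 (Z)-tert-butyl[(4-iodopent-3-en-1-yl)oxy]dimethylsilane, via ethylidenetriphenylphosphorane 3 (not isolated), via (1-iodoethyl)triphenylphosphonium iodide 4 (not isolated), via (1-iodoethylidene)triphenylphosphorane 5 (not isolated)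
Conditions: 2, n-BuLi, THF, 0 °C to rt; I2, −78 °C; NaN(SiMe3)2, −20 °C; then 1, −78 °C to rt
Reagents that add atoms: iodine, II
Why: Stork–Zhao-type Wittig olefination, in which the non-stabilised α-iodo ylide 5 adds to aldehyde 1 under kinetic control through the cis-oxaphosphetane, which should place iodine cis to the chain and so fix the later C1=C10 geometry (Z in 6).

Step 2
Reactants: 1 3-[(tert-butyldimethylsilyl)oxy]propanal; 7 methyl acrylate
Product: 8 methyl 5-[(tert-butyldimethylsilyl)oxy]-3-hydroxy-2-methylidenepentanoate (racemic)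
Conditions: DABCO, excess 7, MeOH (cat.), rt
Reagents that add atoms: none
Why: Morita–Baylis–Hillman reaction, in which DABCO adds to the acrylate and the resulting enolate adds to the unhindered aldehyde; the carbinol centre is formed racemic, which is immaterial because it becomes sp2 in step 3.

Step 3
Reactants: 8 methyl 5-[(tert-butyldimethylsilyl)oxy]-3-hydroxy-2-methylidenepentanoate
Product: 9 methyl (2Z)-2-(bromomethyl)-5-[(tert-butyldimethylsilyl)oxy]pent-2-enoate
Conditions: NBS, Me2S, CH2Cl2, 0 °C to rt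
Reagents that add atoms: N-bromosuccinimide, O=C1CCC(=O)N1Br
Why: Corey–Kim-type activation of the allylic alcohol followed by SN2' attack of bromide at the terminal methylene transposes the allylic system and should give the thermodynamically preferred Z-2-(bromomethyl)enoate without touching the silyl ether.

Step 4
Reactants: 9 methyl (2Z)-2-(bromomethyl)-5-[(tert-butyldimethylsilyl)oxy]pent-2-enoate; 10 but-2-ynal
Product: 12 (4S,5R)-4-{2-[(tert-butyldimethylsilyl)oxy]ethyl}-3-methylidene-5-(prop-1-yn-1-yl)oxolan-2-one, via open-chain hydroxy ester 11 (not isolated)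
Conditions: CrCl2 (10 mol%), chiral carbazole-bridged bis(oxazoline) ligand (12 mol%), i-Pr2NEt (30 mol%), Mn, Cp2ZrCl2, THF, rt; aqueous work-up; then TsOH·H2O (cat.), CH2Cl2, rt
Reagents that add atoms: none
Why: Chromium-catalysed asymmetric Nozaki–Hiyama-type 2-(alkoxycarbonyl)allylation followed by lactonisation, in which the γ-substituted allylchromium (substituent cis to CH2Cr) adds through a closed chair transition state to give the syn adduct 11 and hence the cis-lactone, while the chiral bis(oxazoline) on chromium selects the aldehyde face and sets C6 (R) and C7 (S).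

Step 5
Reactants: 12 (4S,5R)-4-{2-[(tert-butyldimethylsilyl)oxy]ethyl}-3-methylidene-5-(prop-1-yn-1-yl)oxolan-2-one
Product: 13 (3R,4S,5R)-4-{2-[(tert-butyldimethylsilyl)oxy]ethyl}-3-methyl-5-(prop-1-yn-1-yl)oxolan-2-one
Conditions: LiBH(s-Bu)3, THF, −78 °C; then AcOH in THF, −78 °C
Reagents that add atoms: none
Why: Conjugate (1,4) hydride reduction of the α-methylene lactone gives the lactone enolate, and kinetic protonation at −78 °C should occur on the face opposite to the two cis substituents at C6 and C7, which places the new C13 methyl cis to them (11R).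

Step 6
Reactants: 13 (3R,4S,5R)-4-{2-[(tert-butyldimethylsilyl)oxy]ethyl}-3-methyl-5-(prop-1-yn-1-yl)oxolan-2-one
Product: 14 (3R,4S,5R)-4-(2-hydroxyethyl)-3-methyl-5-(prop-1-yn-1-yl)oxolan-2-one
Conditions: HF·pyridine, THF, 0 °C to rt
Reagents that add atoms: none
Why: Fluoride-mediated desilylation of a primary silyl ether under mildly acidic conditions that leave the γ-lactone, its α-stereocentre and the alkyne intact.

Step 7
Reactants: 14 (3R,4S,5R)-4-(2-hydroxyethyl)-3-methyl-5-(prop-1-yn-1-yl)oxolan-2-one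
Product: 15 2-[(2R,3S,4R)-4-methyl-5-oxo-2-(prop-1-yn-1-yl)oxolan-3-yl]acetaldehyde
Conditions: Dess–Martin periodinane, pyridine, CH2Cl2, 0 °C to rt
Reagents that add atoms: none
Why: Dess–Martin oxidation of the primary alcohol under buffered conditions gives the aldehyde, which has no stereocentre at its α-carbon and no β-leaving group.

Step 8
Reactants: 15 2-[(2R,3S,4R)-4-methyl-5-oxo-2-(prop-1-yn-1-yl)oxolan-3-yl]acetaldehyde; 6 (Z)-tert-butyl[(4-iodopent-3-en-1-yl)oxy]dimethylsilane
Product: 16 (3R,4S,5R)-4-[(2S,3Z)-6-[(tert-butyldimethylsilyl)oxy]-2-hydroxy-3-methylhex-3-en-1-yl]-3-methyl-5-(prop-1-yn-1-yl)oxolan-2-one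
Conditions: CrCl2 (10 mol%), chiral oxazoline–sulfonamide ligand (11 mol%), 1,8-bis(dimethylamino)naphthalene (11 mol%), NiCl2·(2,9-dimethyl-1,10-phenanthroline) (2 mol%), Mn, Cp2ZrCl2, LiCl, MeCN, rt
Reagents that add atoms: none
Why: Catalytic asymmetric Nozaki–Hiyama–Kishi coupling, in which nickel activates the alkenyl iodide and passes the alkenyl group to chromium with retention of the Z geometry, the alkenylchromium adds to the aldehyde but not to the lactone, and the chiral sulfonamide ligand on chromium should control the aldehyde face to give the 9S carbinol.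

Step 9
Reactants: 16 (3R,4S,5R)-4-[(2S,3Z)-6-[(tert-butyldimethylsilyl)oxy]-2-hydroxy-3-methylhex-3-en-1-yl]-3-methyl-5-(prop-1-yn-1-yl)oxolan-2-one
Product: 17 (3R,4S,5R)-4-[(2S,3Z)-2,6-bis[(tert-butyldimethylsilyl)oxy]-3-methylhex-3-en-1-yl]-3-methyl-5-(prop-1-yn-1-yl)oxolan-2-one
Conditions: TBSOTf, 2,6-lutidine, CH2Cl2, −78 °C
Reagents that add atoms: tert-butyldimethylsilyl trifluoromethanesulfonate, CC(C)(C)[Si](C)(C)OS(=O)(=O)C(F)(F)F
Why: Silylation of the hindered secondary allylic alcohol with the silyl triflate and a non-nucleophilic base, which should not enolise the lactone at −78 °C.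

Step 10
Reactants: 17 (3R,4S,5R)-4-[(2S,3Z)-2,6-bis[(tert-butyldimethylsilyl)oxy]-3-methylhex-3-en-1-yl]-3-methyl-5-(prop-1-yn-1-yl)oxolan-2-one
Product: 18 (3R,4S,5R)-4-[(2S,3Z)-2-[(tert-butyldimethylsilyl)oxy]-6-hydroxy-3-methylhex-3-en-1-yl]-3-methyl-5-(prop-1-yn-1-yl)oxolan-2-one
Conditions: HF·pyridine, pyridine, THF, 0 °C
Reagents that add atoms: none
Why: Selective desilylation, since buffered HF·pyridine should cleave the unhindered primary silyl ether much faster than the hindered secondary allylic one.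

Step 11
Reactants: 18 (3R,4S,5R)-4-[(2S,3Z)-2-[(tert-butyldimethylsilyl)oxy]-6-hydroxy-3-methylhex-3-en-1-yl]-3-methyl-5-(prop-1-yn-1-yl)oxolan-2-one
Product: 19 (3Z,5S)-5-[(tert-butyldimethylsilyl)oxy]-4-methyl-6-[(2R,3S,4R)-4-methyl-5-oxo-2-(prop-1-yn-1-yl)oxolan-3-yl]hex-3-enal
Conditions: Dess–Martin periodinane, pyridine, CH2Cl2, 0 °C; crude aldehyde used at once
Reagents that add atoms: none
Why: Dess–Martin oxidation buffered with pyridine should give the β,γ-unsaturated aldehyde without migration of the Z-C1=C10 double bond into conjugation, provided the aldehyde is not stored or chromatographed.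

Step 12
Reactants: 19 (3Z,5S)-5-[(tert-butyldimethylsilyl)oxy]-4-methyl-6-[(2R,3S,4R)-4-methyl-5-oxo-2-(prop-1-yn-1-yl)oxolan-3-yl]hex-3-enal
Product: 20 (1(10)Z,4E)-(3S,6R,7S,9S,11R)-9-[(tert-butyldimethylsilyl)oxy]-3-[(triethylsilyl)oxy]germacra-1(10),4-dien-12,6-olide
Conditions: Ni(cod)2 (20 mol%), 1,3-bis(2,4,6-trimethylphenyl)imidazol-2-ylidene (IMes, 20 mol%), Et3SiH (3 equiv), THF, rt, 19 added by syringe pump to 0.005 M
Reagents that add atoms: triethylsilane, CC[SiH](CC)CC
Why: Zerovalent nickel carrying the small carbene binds the C4≡C5 alkyne and the C3 aldehyde and couples them oxidatively to an oxanickelacyclopentene (new C3–C4 bond), after which Et3SiH cleaves the Ni–O bond by sigma-bond metathesis and C–H reductive elimination at C5 releases the silyl ether and the catalyst. The closest known reaction type is the nickel-catalysed reductive alkyne–aldehyde macrocyclisation of methyl-capped ynals, which closes 12- and 14-membered rings with an endocyclic trisubstituted alkene. The 10-membered carbocycle closes in the 10-endo-dig mode at the alkyne (10-exo-trig at the carbonyl), and cis addition of H and C3 across the alkyne fixes C4=C5 as E within the ring. The C3 configuration is relayed from C6: allylic 1,3-strain with the C15 methyl holds the C6–H bond in the plane of the forming alkene, so C7 leaves on one face of the planar nickelacycle, C2 must sit on that same face to close the ring, and this arrangement corresponds to 3S. The step needs bonding at C4 and not C5 (the alternative is a 9-membered ring with an exocyclic ethylidene), which the small carbene and the branched, lactone-bearing C6 should secure by steering C–C formation to the methyl-bearing alkyne terminus, and it needs ring closure over oligomerisation, which slow addition at high dilution and the two turn elements (Z-C1=C10 alkene, cis-lactone) should secure.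

Step 13
Reactants: 20 (1(10)Z,4E)-(3S,6R,7S,9S,11R)-9-[(tert-butyldimethylsilyl)oxy]-3-[(triethylsilyl)oxy]germacra-1(10),4-dien-12,6-olide
Product: 21 (1(10)Z,4E)-(3S,6R,7S,9S,11R)-9-[(tert-butyldimethylsilyl)oxy]-3-hydroxygermacra-1(10),4-dien-12,6-olide
Conditions: PPTS (cat.), MeOH/CH2Cl2, 0 °C
Reagents that add atoms: none
Why: Acid-catalysed methanolysis removes the triethylsilyl ether selectively, the bulkier tert-butyldimethylsilyl ether at C9 being far slower to solvolyse.

Step 14
Reactants: 21 (1(10)Z,4E)-(3S,6R,7S,9S,11R)-9-[(tert-butyldimethylsilyl)oxy]-3-hydroxygermacra-1(10),4-dien-12,6-olide; 22 (R)-2-methylbutanoic acid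
Product: 23 (1(10)Z,4E)-(3S,6R,7S,9S,11R)-9-[(tert-butyldimethylsilyl)oxy]-3-{[(2R)-2-methylbutanoyl]oxy}germacra-1(10),4-dien-12,6-olide
Conditions: DCC, DMAP (cat.), CH2Cl2, 0 °C to rt
Reagents that add atoms: none
Why: Steglich esterification, in which the carbodiimide-activated acid is transferred by DMAP to the secondary allylic alcohol with retention at C3 and without racemisation of the α-alkyl acyl stereocentre.

Step 15
Reactants: 23 (1(10)Z,4E)-(3S,6R,7S,9S,11R)-9-[(tert-butyldimethylsilyl)oxy]-3-{[(2R)-2-methylbutanoyl]oxy}germacra-1(10),4-dien-12,6-olide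
Product: 24 (1(10)Z,4E)-(3S,6R,7S,9S,11R)-9-hydroxy-3-{[(2R)-2-methylbutanoyl]oxy}germacra-1(10),4-dien-12,6-olide
Conditions: HF·pyridine, pyridine, THF, 0 °C to rt
Reagents that add atoms: none
Why: Buffered fluoride desilylation frees the C9 alcohol under conditions mild enough to spare the allylic ester, the lactone and the acid-sensitive 1(10),4-diene.

**Compound list**

1 | 3-[(tert-butyldimethylsilyl)oxy]propanal | CC(C)(C)[Si](C)(C)OCCC=O | starting material
2 | ethyltriphenylphosphonium iodide | CC[P+](c1ccccc1)(c1ccccc1)c1ccccc1.[I-] | starting material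
3 | ethylidenetriphenylphosphorane | CC=P(c1ccccc1)(c1ccccc1)c1ccccc1 | intermediate
4 | (1-iodoethyl)triphenylphosphonium iodide (racemic) | CC(I)[P+](c1ccccc1)(c1ccccc1)c1ccccc1.[I-] | intermediate
5 | (1-iodoethylidene)triphenylphosphorane | CC(I)=P(c1ccccc1)(c1ccccc1)c1ccccc1 | intermediate
6 | (Z)-tert-butyl[(4-iodopent-3-en-1-yl)oxy]dimethylsilane (iodine cis to the CH2 chain) | CC(C)(C)[Si](C)(C)OCC/C=C(/C)I | intermediate
7 | methyl acrylate | C=CC(=O)OC | starting material
8 | methyl 5-[(tert-butyldimethylsilyl)oxy]-3-hydroxy-2-methylidenepentanoate (racemic) | COC(=O)C(=C)C(O)CCO[Si](C)(C)C(C)(C)C | intermediate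
9 | methyl (2Z)-2-(bromomethyl)-5-[(tert-butyldimethylsilyl)oxy]pent-2-enoate | COC(=O)/C(CBr)=C/CCO[Si](C)(C)C(C)(C)C | intermediate
10 | but-2-ynal | CC#CC=O | starting material
11 | methyl (3S,4R)-3-{2-[(tert-butyldimethylsilyl)oxy]ethyl}-4-hydroxy-2-methylidenehept-5-ynoate | CC(C)(C)[Si](C)(C)OCC[C@H]([C@H](C#CC)O)C(=C)C(=O)OC | intermediate
12 | (4S,5R)-4-{2-[(tert-butyldimethylsilyl)oxy]ethyl}-3-methylidene-5-(prop-1-yn-1-yl)oxolan-2-one (4,5-cis) | CC(C)(C)[Si](C)(C)OCC[C@@H]1[C@H](C#CC)OC(=O)C1=C | intermediate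
13 | (3R,4S,5R)-4-{2-[(tert-butyldimethylsilyl)oxy]ethyl}-3-methyl-5-(prop-1-yn-1-yl)oxolan-2-one (all-cis) | CC(C)(C)[Si](C)(C)OCC[C@@H]1[C@H](C#CC)OC(=O)[C@@H]1C | intermediate
14 | (3R,4S,5R)-4-(2-hydroxyethyl)-3-methyl-5-(prop-1-yn-1-yl)oxolan-2-one | OCC[C@@H]1[C@H](C#CC)OC(=O)[C@@H]1C | intermediate
15 | 2-[(2R,3S,4R)-4-methyl-5-oxo-2-(prop-1-yn-1-yl)oxolan-3-yl]acetaldehyde | O=CC[C@@H]1[C@H](C#CC)OC(=O)[C@@H]1C | intermediate
16 | (3R,4S,5R)-4-[(2S,3Z)-6-[(tert-butyldimethylsilyl)oxy]-2-hydroxy-3-methylhex-3-en-1-yl]-3-methyl-5-(prop-1-yn-1-yl)oxolan-2-one | CC(C)(C)[Si](C)(C)OCC/C=C(/C)[C@@H](O)C[C@@H]1[C@H](C#CC)OC(=O)[C@@H]1C | intermediate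
17 | (3R,4S,5R)-4-[(2S,3Z)-2,6-bis[(tert-butyldimethylsilyl)oxy]-3-methylhex-3-en-1-yl]-3-methyl-5-(prop-1-yn-1-yl)oxolan-2-one | CC(C)(C)[Si](C)(C)OCC/C=C(/C)[C@@H](O[Si](C)(C)C(C)(C)C)C[C@@H]1[C@H](C#CC)OC(=O)[C@@H]1C | intermediate
18 | (3R,4S,5R)-4-[(2S,3Z)-2-[(tert-butyldimethylsilyl)oxy]-6-hydroxy-3-methylhex-3-en-1-yl]-3-methyl-5-(prop-1-yn-1-yl)oxolan-2-one | OCC/C=C(/C)[C@@H](O[Si](C)(C)C(C)(C)C)C[C@@H]1[C@H](C#CC)OC(=O)[C@@H]1C | intermediate
19 | (3Z,5S)-5-[(tert-butyldimethylsilyl)oxy]-4-methyl-6-[(2R,3S,4R)-4-methyl-5-oxo-2-(prop-1-yn-1-yl)oxolan-3-yl]hex-3-enal | O=CC/C=C(/C)[C@@H](O[Si](C)(C)C(C)(C)C)C[C@@H]1[C@H](C#CC)OC(=O)[C@@H]1C | intermediate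
20 | (1(10)Z,4E)-(3S,6R,7S,9S,11R)-9-[(tert-butyldimethylsilyl)oxy]-3-[(triethylsilyl)oxy]germacra-1(10),4-dien-12,6-olide (10-membered ring C1–C10, lactone O on C6, H-6/H-7 cis) | CC[Si](CC)(CC)O[C@H]1C/C=C(/C)[C@@H](O[Si](C)(C)C(C)(C)C)C[C@@H]2[C@H](/C=C/1C)OC(=O)[C@@H]2C | intermediate
21 | (1(10)Z,4E)-(3S,6R,7S,9S,11R)-9-[(tert-butyldimethylsilyl)oxy]-3-hydroxygermacra-1(10),4-dien-12,6-olide | O[C@H]1C/C=C(/C)[C@@H](O[Si](C)(C)C(C)(C)C)C[C@@H]2[C@H](/C=C/1C)OC(=O)[C@@H]2C | intermediate
22 | (R)-2-methylbutanoic acid | CC[C@@H](C)C(=O)O | starting material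
23 | (1(10)Z,4E)-(3S,6R,7S,9S,11R)-9-[(tert-butyldimethylsilyl)oxy]-3-{[(2R)-2-methylbutanoyl]oxy}germacra-1(10),4-dien-12,6-olide | CC[C@@H](C)C(=O)O[C@H]1C/C=C(/C)[C@@H](O[Si](C)(C)C(C)(C)C)C[C@@H]2[C@H](/C=C/1C)OC(=O)[C@@H]2C | intermediate
24 | (1(10)Z,4E)-(3S,6R,7S,9S,11R)-9-hydroxy-3-{[(2R)-2-methylbutanoyl]oxy}germacra-1(10),4-dien-12,6-olide (CNP0276536.2) | CC[C@@H](C)C(=O)O[C@H]1C/C=C(/C)[C@@H](O)C[C@@H]2[C@H](/C=C/1C)OC(=O)[C@@H]2C | target

**Step count and risks**

Total steps: 15. Longest linear sequence: 14 (steps 2 to 15, from aldehyde 1); step 1 is a one-step side branch.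

Steps most likely to fail:

Step 12 (ring closure). The closure may fail through ionisation of the propargylic C6–O lactone bond by zerovalent nickel, through competing 9-membered exo closure or oligomerisation, through drift of the skipped enal into conjugation, or through delivery of the wrong aldehyde face. The fallback sets out from 17 and closes the same bond with chromium. Hydrozirconation with Cp2Zr(H)Cl in THF places zirconium on the less hindered, methyl-bearing alkyne carbon, and quenching with I2 should give the E-alkenyl iodide F1. Buffered HF·pyridine then frees the primary alcohol F2, and Dess–Martin oxidation with pyridine gives the iodo aldehyde F3. An intramolecular Nozaki–Hiyama–Kishi reaction (excess CrCl2, catalytic NiCl2, DMSO/THF, high dilution) should close C3–C4 with retention of the alkene geometry and return to the route at 21. If either closure favours the 3R alcohol F4, Mitsunobu esterification of F4 with acid 22 (PPh3, diisopropyl azodicarboxylate) inverts C3 and returns to the route at 23.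

Step 5 (C11). The kinetic cis selectivity may be lost by proton exchange and equilibration of the α-centre during the enolate quench, and the enolate may add to unreacted 12. The fallback sets out from 12 and replaces enolate protonation by face-selective delivery of H2 to the alkene. Co2(CO)8 in CH2Cl2 masks the alkyne as the dicobalt hexacarbonyl complex F5, which also adds bulk to the hindered face. Diimide (2-nitrobenzenesulfonylhydrazide, Et3N, rt) should then add both hydrogens cis from the open face to give the reduced complex F6. Oxidative decomplexation with (NH4)2Ce(NO3)6 in acetone at low temperature releases the alkyne and returns to the route at 13.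

Step 8 (C9). Facial selectivity at the aldehyde may be poor, because ligand control is less certain for a Z-trisubstituted alkenyl iodide and the lactone stereocentres may be mismatched with the ligand. The fallback sets out from the C9-epimeric mixture of 16. Dess–Martin oxidation with pyridine gives the Z-enone F7, and Corey–Bakshi–Shibata reduction (methyl oxazaborolidine, catecholborane, toluene, −78 °C) should set 9S under reagent control without touching the alkyne or lactone, returning to the route at 16.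

**Further compounds**

F1 | step 12 | (3R,4S,5R)-4-[(2S,3Z)-2,6-bis[(tert-butyldimethylsilyl)oxy]-3-methylhex-3-en-1-yl]-5-[(1E)-2-iodoprop-1-en-1-yl]-3-methyloxolan-2-one | CC(C)(C)[Si](C)(C)OCC/C=C(/C)[C@@H](O[Si](C)(C)C(C)(C)C)C[C@@H]1[C@H](/C=C(/I)C)OC(=O)[C@@H]1C
F2 | step 12 | (3R,4S,5R)-4-[(2S,3Z)-2-[(tert-butyldimethylsilyl)oxy]-6-hydroxy-3-methylhex-3-en-1-yl]-5-[(1E)-2-iodoprop-1-en-1-yl]-3-methyloxolan-2-one | OCC/C=C(/C)[C@@H](O[Si](C)(C)C(C)(C)C)C[C@@H]1[C@H](/C=C(/I)C)OC(=O)[C@@H]1C
F3 | step 12 | (3Z,5S)-5-[(tert-butyldimethylsilyl)oxy]-6-{(2R,3S,4R)-2-[(1E)-2-iodoprop-1-en-1-yl]-4-methyl-5-oxooxolan-3-yl}-4-methylhex-3-enal | O=CC/C=C(/C)[C@@H](O[Si](C)(C)C(C)(C)C)C[C@@H]1[C@H](/C=C(/I)C)OC(=O)[C@@H]1C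
F4 | step 12 | (1(10)Z,4E)-(3R,6R,7S,9S,11R)-9-[(tert-butyldimethylsilyl)oxy]-3-hydroxygermacra-1(10),4-dien-12,6-olide (C3 epimer of 21) | O[C@@H]1C/C=C(/C)[C@@H](O[Si](C)(C)C(C)(C)C)C[C@@H]2[C@H](/C=C/1C)OC(=O)[C@@H]2C
F5 | step 5 | hexacarbonyldicobalt complex of the alkyne of 12 | C[C]12[C]3([C@@H]4OC(=O)C(=C)[C@@H]4CCO[Si](C)(C)C(C)(C)C)[Co]1(=C=O)(=C=O)(=C=O)[Co]23(=C=O)(=C=O)=C=O
F6 | step 5 | hexacarbonyldicobalt complex of the alkyne of 13 | C[C]12[C]3([C@@H]4OC(=O)[C@H](C)[C@@H]4CCO[Si](C)(C)C(C)(C)C)[Co]1(=C=O)(=C=O)(=C=O)[Co]23(=C=O)(=C=O)=C=O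
F7 | step 8 | (3R,4S,5R)-4-[(3Z)-6-[(tert-butyldimethylsilyl)oxy]-3-methyl-2-oxohex-3-en-1-yl]-3-methyl-5-(prop-1-yn-1-yl)oxolan-2-one | CC(C)(C)[Si](C)(C)OCC/C=C(/C)C(=O)C[C@@H]1[C@H](C#CC)OC(=O)[C@@H]1C
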